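**The pitfall.** Here a peak misleads: the beta run reads 65.1% of intermediate at 0.417 d but 29.4% at 3.00 d, and the question stands later, at 5.0 d.

| setting | beta | alpha | gamma | theta | ash | alder | maple | cedar |
|---|---|---|---|---|---|---|---|---|
| starting material | 0.079 M | 0.053 M | 0.12 M | 0.079 M | 0.079 M | 0.079 M | 0.079 M | 0.079 M |
| partner | 1 equiv | 1 equiv | 1 equiv | 1.5 equiv | 1.00 equiv | 1.00 equiv | 1.00 equiv | 1.00 equiv (fed, over 5.00 d) |
| remark | run made earlier | run made earlier | run made earlier | run made earlier | everything together in a closed stirred flask, run for 5.0 d | plug flow through a tube for 5.0 d, no back-mixing | a single well-mixed tank run continuously and read at steady state, 5.0 d in it on average | all but partner at the start; partner goes in evenly over 5.00 d, the run ends at 5.0 d |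
| time |  |  |  |  | 5.0 d | 5.0 d |  | 5.0 d |

| run | time / d | intermediate / % | product / % |
|---|---|---|---|
| beta | 0.250 | 58.2 | 5.1 |
| beta | 0.417 | 65.1 | 11.5 |
| beta | 0.833 | 60.2 | 26.1 |
| beta | 1.67 | 43.6 | 46.6 |
| beta | 3.00 | 29.4 | 68.5 |
| alpha | 0.500 | 60.0 | 10.4 |
| alpha | 0.833 | 58.8 | 23.3 |
| alpha | 1.67 | 44.7 | 45.4 |
| alpha | 3.00 | 27.2 | 64.3 |
| alpha | 6.00 | 13.4 | 79.9 |
| gamma | 0.500 | 68.0 | 15.4 |
| gamma | 0.833 | 64.5 | 26.8 |
| gamma | 1.67 | 46.4 | 49.3 |
| gamma | 3.00 | 28.9 | 68.3 |
| gamma | 6.00 | 13.8 | 84.7 |
| theta | 1.25 | 56.6 | 42.6 |
| theta | 2.50 | 31.6 | 68.5 |
| theta | 4.00 | 19.2 | 81.1 |
| theta | 5.00 | 17.4 | 82.8 |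
| theta | 6.00 | 13.8 | 86.1 |

(each reading ± 1 percentage point)

- the set-up with the highest amount of intermediate at the outlet or at the end, in percent of the starting material put in ("none" if the first two lie within 2 percentage points) (ash / alder / maple / cedar / none)
- amount of intermediate at the outlet or at the end, in percent of the starting material put in, ash
- amount of intermediate at the outlet or at the end, in percent of the starting material put in, alder
- amount of intermediate at the outlet or at the end, in percent of the starting material put in, maple
- amount of intermediate at the outlet or at the end, in percent of the starting material put in, cedar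

- the stated concentrations are those of everything mixed, before any reaction; amounts are the same in each set-up
- steps under discussion: starting material + partner -> intermediate + by-product; intermediate <-> product
- the feed brings no volume worth counting
- the earlier runs were made in a closed, stirred flask

**One balance.** We write the balance of partner: what has gone of it equals, in amount, intermediate plus product. So intermediate equals partner used times the share of intermediate in that sum. Which factor must we know well?

**What matters.** The first reading of the beta run, taken as second order with equal charges, gives a first-step rate constant times c(starting material) of 6.90 d⁻¹. In ash this leaves 2.82% of partner, and 0.5 of that rate leaves 5.48%, so an error here moves ash little. In maple the tank balance leaves 15.6% against 21.4%, a wider gap. Starting concentration does not show in the share within the scatter: at 3.00 d the share reads 29.7% in the alpha run and 29.7% in the gamma run. An error in the share reaches ash multiplied by the 97.2% of partner used, so the share is the number to know.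

**Our reckoning.** The theta run at 5.00 d reads 17.4% for the intermediate share, intermediate over intermediate plus product. By this estimate ash holds 16.9%, and alder, whose portions each age as in a closed flask, the same. Taking cedar's partner as reacting on arrival, a rough estimate, its portions average 2.50 d old; the theta share at 2.50 d then gives 31.6%, more than our figure for ash. Maple's share we leave unreckoned.

**The result.** The forecast gave 17%, 17%, 28.5% and 34% and chose cedar, reasoning that “the feed limits formation, so intermediate is made late”. The flasks give 17.1% for ash, 17.1% for alder, 28.2% for maple and 32.3% for cedar, so cedar leads.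

    starting material + partner → intermediate + by-product (k = 3.90 L mol⁻¹ h⁻¹)
    intermediate ⇌ product (K = 7.40, k = 0.0230 h⁻¹)

In ash, 5.13% of starting material remained at 2.50 d, and by 5.00 d intermediate had fallen from 33.1% to 17.1% while product rose from 61.7% to 80.3%. In cedar, 13.1% of the charged partner was left at 5.00 d, with 32.3% of intermediate beside 54.6% of product. The share in ash at 5.00 d is 17.6%. In the flask like alder with 0.250 equiv of partner, the limiting reagent, 0% of partner remains at 5.00 d; our share applied to that charge gives 4.34%, and the flask holds 4.04% of intermediate.

The runs are calculated from invented constants; noise was put on by code.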